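**Retrosynthetic overview**

1. Target 34 ⇐ anti epoxidation of the Z C4=C5 bond, unmasking of the C11=C13 methylene, O8/O9 acylation and C9 reduction ⇐ ten-membered keto ester 25.
2. 25 ⇐ two-carbon ring enlargement of cyclooctenone 20 through its enol silane 21: formal [2+2] with methyl propiolate across C9=C2, then 4π opening of the C9–C2 bond. The alkyne supplies C10, C1 and C14.
3. Enabling feature: the oxygen-bearing C9 sits next to C10, which carries C14O2Me and the C1=C10 bond. These are a ketone carbon and two inserted propiolate carbons; without C10 and C1 the ring atoms C2–C9 form a cyclooct-4-enone, whose necessarily Z C4=C5 bond matches the cis 4,5-epoxide.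
4. 20 ⇐ ring-closing metathesis (C4=C5) on a cis-fused γ-lactone. C5–C9, C11, C12 and the stereocentres C6, C7, C8 come from diacetone-D-glucose (sugar C1–C5 = C5–C9; 3-C-branch = C11/C12).
5. Ring order: furanose (chiral pool) → γ-lactone → cyclooctene → transient cyclobutene → cyclodecadiene → oxirane.

Key step: step 15

Remark: germacrane numbering is used (C1=C10 bearing C14O2Me, C4(C15)–C5 oxirane, C6–O lactone to C12, C8 methacrylate, C9 acetate); the SMILES is read as 4R,5S,6R,7R,8S,9S, that is a cis-fused lactone, O8 cis and O9 trans to it, an oxirane derived from a Z alkene and anti to O6, and C2/C9 cis on C1=C10; centres formed as inconsequential mixtures are left undefined in the SMILES.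

**Route**

Step 1
Reactants: 1 diacetone-D-glucose (1,2:5,6-di-O-isopropylidene-α-D-glucofuranose)
Product: 2 1,2:5,6-di-O-isopropylidene-α-D-ribo-hexofuranos-3-ulose
Conditions: TEMPO (cat.), KBr (cat.), NaOCl, NaHCO3, CH2Cl2/H2O, 0 °C
Reagents that add atoms: none
Why: TEMPO/NaOCl oxidation of the single free secondary hydroxyl should give the 3-ulose; no stereocentre is created and both acetals tolerate the bicarbonate-buffered medium.

Step 2
Reactants: 2 the 3-ulose; 3 trimethyl phosphonoacetate
Product: 4 methyl 2-(3-deoxy-1,2:5,6-di-O-isopropylidene-α-D-ribo-hexofuranos-3-ylidene)acetate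
Conditions: NaH, THF, 0 °C to rt
Reagents that add atoms: trimethyl phosphonoacetate 3, COC(=O)CP(=O)(OC)OC
Why: Horner–Wadsworth–Emmons olefination of the electrophilic furanos-3-ulose should give the ylidene ester, whose E/Z geometry is irrelevant because the double bond is saturated in step 3.

Step 3
Reactants: 4 the ylidene ester
Product: 5 3-deoxy-3-C-(methoxycarbonylmethyl)-1,2:5,6-di-O-isopropylidene-α-D-allofuranose
Conditions: H2 (1 atm), 10% Pd/C, EtOAc, rt
Reagents that add atoms: none
Why: Heterogeneous hydrogenation should deliver hydrogen to the convex β-face of the cis-fused furanose–dioxolane, anti to the 1,2-acetonide, so that the C-branch at sugar C3 (C7 of the target) ends up cis to O2 (O6) and on the same Fischer side as O4 (O8), the allo arrangement that carries the C6/C7/C8 triad.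

Step 4
Reactants: 5 the allo ester
Product: 7 3-deoxy-3-C-(methoxycarbonylmethyl)-1,2-O-isopropylidene-α-D-ribo-pentodialdo-1,4-furanose, via diol 6 (not isolated)
Conditions: H5IO6, EtOAc, rt
Reagents that add atoms: none
Why: Periodic acid should hydrolyse the more labile terminal dioxolane and then cleave the liberated glycol (Malaprade cleavage) in one pot, excising sugar C6 and leaving sugar C5 (C9) as the aldehyde without touching a stereocentre.

Step 5
Reactants: 7 the aldehyde; 8 4-bromo-2-methylbut-1-ene (as its Grignard reagent)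
Product: 9 3-deoxy-3-C-(methoxycarbonylmethyl)-5-C-(3-methylbut-3-enyl)-1,2-O-isopropylidene-α-D-ribofuranose (both epimers at sugar C5 = C9)
Conditions: 8, Mg, THF, rt; then 7, THF, −78 °C; H2O
Reagents that add atoms: 3-methylbut-3-enylmagnesium bromide (from 8 and Mg), CC(=C)CC[Mg]Br
Why: Grignard 1,2-addition to the aldehyde at −78 °C should outrun attack on the methyl ester; the new C9 carbinol centre is expected as an epimer mixture, which is of no consequence because C9 is oxidised in step 13.

Step 6
Reactants: 9 the C9 carbinol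
Product: 10 5-O-(2-naphthylmethyl) ether of 9
Conditions: 2-naphthylmethyl 2,2,2-trichloroacetimidate, TfOH (cat.), CH2Cl2, −20 °C
Reagents that add atoms: 2-naphthylmethyl 2,2,2-trichloroacetimidate, N=C(OCc1ccc2ccccc2c1)C(Cl)(Cl)Cl
Why: Acid-catalysed O-alkylation with the trichloroacetimidate works on hindered secondary alcohols without base (no alkoxide that could attack the ester), and the naphthylmethyl ether should survive the aqueous acid of step 7 and be removable by DDQ next to a silyl ether.

Step 7
Reactants: 10 the naphthylmethyl ether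
Product: 11 3-C-(carboxymethyl)-3-deoxy-5-C-(3-methylbut-3-enyl)-5-O-(2-naphthylmethyl)-D-ribofuranose 2-O-lactone (lactol; anomers)
Conditions: AcOH/H2O (4:1), 80 °C
Reagents that add atoms: none
Why: Acid hydrolysis of the 1,2-acetonide frees the anomeric hydroxyl and O2 (O6), and O6, the only free hydroxyl that can reach the ester because O8 is still the furanose ring oxygen, should close the cis-fused γ-lactone (lactonisation), which fixes the O6/O8 differentiation needed later.

Step 8
Reactants: 11 the lactol lactone; 12 methyltriphenylphosphonium bromide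
Product: 13 hydroxy diene lactone (γ-lactone C12→O6; vinyl at C6; at C7 the chain C8H(OH)–C9H(ONAP)–C2H2–C3H2–C4(CH3)=CH2)
Conditions: 12, KN(SiMe3)2, THF, 0 °C; then 11, −78 to 0 °C
Reagents that add atoms: methylenetriphenylphosphorane (from 12 and KN(SiMe3)2), C=P(c1ccccc1)(c1ccccc1)c1ccccc1
Why: Wittig methylenation of the open hydroxy-aldehyde form of the lactol should give the C5 vinyl group and release O8–H; acyl transfer from O6 to the O8 alkoxide would have to pass through a strained 2,6-dioxabicyclo[2.2.1]heptane orthoester and is expected to be slow at or below 0 °C.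

Step 9
Reactants: 13 the hydroxy diene lactone
Product: 14 O8-tert-butyldimethylsilyl ether of 13
Conditions: tBuMe2SiOTf, 2,6-lutidine, CH2Cl2, −78 °C
Reagents that add atoms: tert-butyldimethylsilyl triflate, CC(C)(C)[Si](C)(C)OS(=O)(=O)C(F)(F)F
Why: Silylation with the triflate and a hindered pyridine base should cap the congested O8–H without generating an alkoxide, blocking lactone migration and later shielding C8–H from enolisation.

Step 10
Reactants: 14 the silylated diene
Product: 15 cyclooctene lactone (ring C2–C9; Z C4=C5; cis-fused C12→O6 lactone; 8-OTBS; 9-ONAP)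
Conditions: second-generation Grubbs catalyst RuCl2(=CHPh)(H2IMes)(PCy3) (5 mol%), PhMe (2 mM), 80 °C
Reagents that add atoms: none
Why: Ring-closing metathesis between the vinyl group and the 1,1-disubstituted alkene, whose chains are held cis on the lactone, should close the eight-membered ring with loss of ethene, and in a cyclooctene the new trisubstituted C4=C5 bond can only be Z.

Step 11
Reactants: 15 the cyclooctene lactone; 16 chloromethyl phenyl sulfide
Product: 18 11-(phenylthiomethyl) lactone (C13 = CH2SPh), via silyl ketene acetal 17 (not isolated)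
Conditions: LiN(iPr)2, THF, −78 °C; Me3SiCl; then 16, ZnBr2 (cat.), CH2Cl2, rt
Reagents that add atoms: chloromethyl phenyl sulfide 16, ClCSc1ccccc1
Why: Zinc bromide-catalysed alkylation of the lactone silyl ketene acetal by the thionium ion from chloromethyl phenyl sulfide (SN1-type α-phenylthiomethylation) should install C13 as a masked exo-methylene; attack from the convex face should place CH2SPh anti to C8, but this C11 centre is erased in step 21.

Step 12
Reactants: 18 the phenylthiomethyl lactone
Product: 19 C9 alcohol (both epimers)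
Conditions: DDQ, CH2Cl2/pH 7 buffer, 0 °C to rt
Reagents that add atoms: none
Why: Oxidative cleavage of the 2-naphthylmethyl ether with DDQ (benzylic hydride abstraction, then hydrolysis of the oxocarbenium ion) should free O9–H while the silyl ether, lactone, aryl sulfide and trisubstituted alkene are not attacked.

Step 13
Reactants: 19 the C9 alcohol
Product: 20 cyclooctenone (C9 ketone; 8-OTBS; Z C4=C5; lactone; CH2SPh)
Conditions: Dess–Martin periodinane, NaHCO3, CH2Cl2, rt
Reagents that add atoms: none
Why: Dess–Martin oxidation under bicarbonate buffer should convert both C9 epimers into the single cyclooctenone without epimerising C8 or oxidising the sulfide.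

Step 14
Reactants: 20 the cyclooctenone
Product: 21 C9=C2 tert-butyldimethylsilyl enol ether of 20
Conditions: LiN(iPr)2, THF, −78 °C; tBuMe2SiCl, DMPU, −78 to 0 °C
Reagents that add atoms: tert-butyldimethylsilyl chloride, CC(C)(C)[Si](C)(C)Cl
Why: Kinetic deprotonation with the hindered amide base should occur at the unhindered C2 methylene rather than at C8–H (flanked by the silyloxy group and the C7 branch) or at the tertiary lactone α-H, and O-silylation then fixes the C9=C2 enol ether regiochemistry needed for the insertion.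

Step 15
Reactants: 21 the enol silane; 22 methyl propiolate
Product: 25 methyl (1(10)E,4Z)-8-(tert-butyldimethylsilyloxy)-9-oxo-13-(phenylthio)-11,13-dihydrogermacra-1(10),4-dien-12,6-olid-14-oate, via cyclobutene 23 (not isolated), via silyloxydiene 24 (not isolated)
Conditions: 22, Tf2NH (5 mol%), CH2Cl2, −78 °C; Et3N, then PhMe, 90 °C; 1 M HCl, THF, 0 °C; Et3N (cat.), CH2Cl2, rt
Reagents that add atoms: methyl propiolate 22, COC(=O)C#C
Why: The silyl triflimide formed from the catalyst activates methyl propiolate, C2 of the enol silane adds to its β-carbon (Mukaiyama–Michael) and the resulting allenoate carbon closes on the silyloxocarbenium carbon C9 (stepwise formal [2+2], 4-exo aldol-type closure), giving the cis-fused 1-silyloxybicyclo[6.2.0]dec-9-ene 23 in which the alkyne carbons have become C1 and C10 and the ester is C14. On warming, the cyclobutene undergoes conrotatory 4π electrocyclic ring opening that cleaves the shared C9–C2 bond, driven by the strain of the four-membered ring and by the silyloxy donor on the breaking bond, so the ten-membered ring is not closed but released from the eight-membered one as the 2-silyloxy-1,3-diene 24. Acid hydrolysis of the dienol silyl ether and amine equilibration through the dienol should give the conjugated keto ester 25 with C9 and C2 cis on C1=C10, the less strained arrangement for a cyclodecenone, which places C14 trans to C2 as in the target. The closest known reaction type is the acid-promoted [2+2] cycloaddition of cycloalkanone silyl enol ethers with propiolates followed by thermal ring opening (two-carbon ring enlargement, also known from enamines). The two stereocentres created in 23 (C9 and C2) are destroyed again, so the face selectivity of the cycloaddition is irrelevant and C6, C7 and C8 are untouched. The step needs regiocontrol (insertion between C9 and C2, secured by the enol silane of step 14) and chemoselectivity (the substrate holds no Michael acceptor, because the methylene lactone is masked as CH2SPh and O8 carries no acyl group).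

Step 16
Reactants: 25 the keto ester
Product: 26 (9S)-9-hydroxy analogue of 25 (O9 trans to O8)
Conditions: NaBH4, CeCl3·7H2O, MeOH/THF, −78 °C
Reagents that add atoms: none
Why: Luche reduction (cerium-activated carbonyl, hard alkoxyborohydride) should favour 1,2- over conjugate addition, and polar Felkin–Anh attack anti to the C8–OSi bond should give the 9S alcohol with O9 trans to O8.

Step 17
Reactants: 26 the C9 alcohol; 27 acetic anhydride
Product: 28 9-O-acetate of 26
Conditions: 27, pyridine, DMAP (cat.), CH2Cl2, 0 °C
Reagents that add atoms: acetic anhydride 27, CC(=O)OC(C)=O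
Why: DMAP-catalysed acetylation of the allylic secondary alcohol should proceed with retention, the only other hydroxyl being silylated.

Step 18
Reactants: 28 the acetate
Product: 29 8-hydroxy-9-acetoxy compound (silyl ether removed)
Conditions: HF·pyridine, pyridine, THF, 0 °C to rt
Reagents that add atoms: none
Why: Buffered HF·pyridine should cleave the secondary silyl ether under mildly acidic conditions, under which acetate migration from O9 to O8 and attack on the lactone or enoate are slow.

Step 19
Reactants: 29 the C8 alcohol; 30 methacrylic anhydride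
Product: 31 8-O-methacrylate of 29
Conditions: 30, Et3N, DMAP (cat.), CH2Cl2, −20 to 0 °C
Reagents that add atoms: methacrylic anhydride 30, CC(=C)C(=O)OC(=O)C(C)=C
Why: DMAP-catalysed acylation with the anhydride at low temperature should esterify O8–H faster than the vicinal acetate can migrate, placing the methacrylate on C8.

Step 20
Reactants: 31 the sulfide
Product: 32 sulfoxide of 31 (both configurations at sulfur)
Conditions: NaIO4, MeOH/THF/H2O, 0 °C to rt
Reagents that add atoms: sodium periodate, [Na+].[O-]I(=O)(=O)=O
Why: Periodate should oxidise the sulfide chemoselectively to the sulfoxide (no epoxidation, no sulfone), the configuration at sulfur being irrelevant.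

Step 21
Reactants: 32 the sulfoxide
Product: 33 4,5-deoxy target (methyl (1(10)E,4Z)-9-acetoxy-8-methacryloyloxygermacra-1(10),4,11(13)-trien-12,6-olid-14-oate)
Conditions: PhMe, NaHCO3 (solid), 80 °C
Reagents that add atoms: none
Why: Thermal syn-elimination of the β-sulfinyl lactone (sulfoxide pyrolysis) can only take the acidic C11–H, so it should unveil the exocyclic C11=C13 methylene; the temperature is kept below that needed for Cope rearrangement of the 1(10),4-diene.

Step 22
Reactants: 33 the triene
Product: 34 target CNP0153978.6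
Conditions: mCPBA, NaHCO3, CH2Cl2, 0 °C
Reagents that add atoms: mCPBA (3-chloroperoxybenzoic acid), OOC(=O)c1cccc(Cl)c1
Why: Prilezhaev epoxidation should take only the electron-rich trisubstituted C4=C5 bond (the three other alkenes are conjugated to carbonyl groups), and peripheral attack on the Z-cycloalkene anti to the allylic C6–O bond, the usual course for medium-ring allylic esters, should set 4R,5S.

**Compound list**

1 | 1,2:5,6-di-O-isopropylidene-α-D-glucofuranose (diacetone-D-glucose) | O[C@@H]1[C@H]2OC(C)(C)O[C@H]2O[C@@H]1[C@H]1COC(C)(C)O1 | starting material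
2 | 1,2:5,6-di-O-isopropylidene-α-D-ribo-hexofuranos-3-ulose | O=C1[C@H]2OC(C)(C)O[C@H]2O[C@@H]1[C@H]1COC(C)(C)O1 | intermediate
3 | trimethyl phosphonoacetate | COC(=O)CP(=O)(OC)OC | starting material
4 | methyl 2-(3-deoxy-1,2:5,6-di-O-isopropylidene-α-D-ribo-hexofuranos-3-ylidene)acetate (E/Z mixture expected) | COC(=O)C=C1[C@H]2OC(C)(C)O[C@H]2O[C@@H]1[C@H]1COC(C)(C)O1 | intermediate
5 | 3-deoxy-3-C-(methoxycarbonylmethyl)-1,2:5,6-di-O-isopropylidene-α-D-allofuranose | COC(=O)C[C@H]1[C@H]2OC(C)(C)O[C@H]2O[C@@H]1[C@H]1COC(C)(C)O1 | intermediate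
6 | 3-deoxy-3-C-(methoxycarbonylmethyl)-1,2-O-isopropylidene-α-D-allofuranose (5,6-diol) | COC(=O)C[C@H]1[C@H]2OC(C)(C)O[C@H]2O[C@@H]1[C@H](O)CO | intermediate (not isolated)
7 | 3-deoxy-3-C-(methoxycarbonylmethyl)-1,2-O-isopropylidene-α-D-ribo-pentodialdo-1,4-furanose | COC(=O)C[C@H]1[C@H]2OC(C)(C)O[C@H]2O[C@@H]1C=O | intermediate
8 | 4-bromo-2-methylbut-1-ene | CC(=C)CCBr | starting material
9 | 3-deoxy-3-C-(methoxycarbonylmethyl)-5-C-(3-methylbut-3-enyl)-1,2-O-isopropylidene-α-D-ribofuranose (C9 epimers) | COC(=O)C[C@H]1[C@H]2OC(C)(C)O[C@H]2O[C@@H]1C(O)CCC(C)=C | intermediate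
10 | 5-O-(2-naphthylmethyl) ether of 9 (C9 epimers) | COC(=O)C[C@H]1[C@H]2OC(C)(C)O[C@H]2O[C@@H]1C(OCc1ccc2ccccc2c1)CCC(C)=C | intermediate
11 | 3-C-(carboxymethyl)-3-deoxy-5-C-(3-methylbut-3-enyl)-5-O-(2-naphthylmethyl)-D-ribofuranose 2-O-lactone (anomers, C9 epimers) | O=C1C[C@H]2[C@@H](O1)C(O)O[C@@H]2C(OCc1ccc2ccccc2c1)CCC(C)=C | intermediate
12 | methyltriphenylphosphonium bromide | C[P+](c1ccccc1)(c1ccccc1)c1ccccc1.[Br-] | starting material
13 | γ-lactone (C12→O6) with vinyl at C6 and, cis to it at C7, the chain C8H(OH)–C9H(ONAP)–CH2CH2C(CH3)=CH2; C6, C7, C8 as in the target | O[C@H](C(OCc1ccc2ccccc2c1)CCC(C)=C)[C@H]1CC(=O)O[C@H]1C=C | intermediate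
14 | O8-tert-butyldimethylsilyl ether of 13 | CC(C)(C)[Si](C)(C)O[C@H](C(OCc1ccc2ccccc2c1)CCC(C)=C)[C@H]1CC(=O)O[C@H]1C=C | intermediate
15 | cyclooctene lactone: ring C2–C9 with Z C4(CH3)=C5, cis-fused C12→O6 γ-lactone at C6–C7, 8-OTBS, 9-ONAP | CC(C)(C)[Si](C)(C)O[C@H]1[C@H]2CC(=O)O[C@H]2/C=C(/C)CCC1OCc1ccc2ccccc2c1 | intermediate
16 | chloromethyl phenyl sulfide | ClCSc1ccccc1 | starting material
17 | trimethylsilyl ketene acetal of lactone 15 (C11=C12) | CC(C)(C)[Si](C)(C)O[C@H]1[C@H]2C=C(O[Si](C)(C)C)O[C@H]2/C=C(/C)CCC1OCc1ccc2ccccc2c1 | intermediate (not isolated)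
18 | 11-(phenylthiomethyl) derivative of 15 (CH2SPh at C11 anti to C8) | CC(C)(C)[Si](C)(C)O[C@H]1[C@H]2[C@H](CSc3ccccc3)C(=O)O[C@H]2/C=C(/C)CCC1OCc1ccc2ccccc2c1 | intermediate
19 | C9 alcohol from 18 (C9 epimers) | CC(C)(C)[Si](C)(C)O[C@H]1[C@H]2[C@H](CSc3ccccc3)C(=O)O[C@H]2/C=C(/C)CCC1O | intermediate
20 | cyclooctenone: C9 ketone, 8-OTBS, Z C4=C5, lactone with 11-CH2SPh | CC(C)(C)[Si](C)(C)O[C@H]1[C@H]2[C@H](CSc3ccccc3)C(=O)O[C@H]2/C=C(/C)CCC1=O | intermediate
21 | C9=C2 tert-butyldimethylsilyl enol ether of 20 | CC(C)(C)[Si](C)(C)O[C@H]1[C@H]2[C@H](CSc3ccccc3)C(=O)O[C@H]2/C=C(/C)C/C=C1/O[Si](C)(C)C(C)(C)C | intermediate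
22 | methyl propiolate | COC(=O)C#C | starting material
23 | cis-fused 1-silyloxybicyclo[6.2.0]dec-9-ene-9-carboxylate (cyclobutene C9–C10=C1–C2; either face) | CC(C)(C)[Si](C)(C)O[C@H]1[C@H]2[C@H](CSc3ccccc3)C(=O)O[C@H]2/C=C(/C)CC2C=C(C(=O)OC)C12O[Si](C)(C)C(C)(C)C | intermediate (not isolated)
24 | ten-membered 9-silyloxy-9,1-diene ester (C9=C10–C1=C2; cis,trans) | CC(C)(C)[Si](C)(C)O[C@H]1[C@H]2[C@H](CSc3ccccc3)C(=O)O[C@H]2/C=C(/C)CC=CC(C(=O)OC)=C1O[Si](C)(C)C(C)(C)C | intermediate (not isolated)
25 | methyl (1(10)E,4Z)-8-(tert-butyldimethylsilyloxy)-9-oxo-13-(phenylthio)-11,13-dihydrogermacra-1(10),4-dien-12,6-olid-14-oate | CC(C)(C)[Si](C)(C)O[C@H]1[C@H]2[C@H](CSc3ccccc3)C(=O)O[C@H]2/C=C(/C)CC/C=C(/C(=O)OC)C1=O | intermediate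
26 | (9S)-9-hydroxy analogue of 25 | CC(C)(C)[Si](C)(C)O[C@H]1[C@H]2[C@H](CSc3ccccc3)C(=O)O[C@H]2/C=C(/C)CC/C=C(/C(=O)OC)[C@@H]1O | intermediate
27 | acetic anhydride | CC(=O)OC(C)=O | starting material
28 | 9-O-acetate of 26 | CC(C)(C)[Si](C)(C)O[C@H]1[C@H]2[C@H](CSc3ccccc3)C(=O)O[C@H]2/C=C(/C)CC/C=C(/C(=O)OC)[C@@H]1OC(C)=O | intermediate
29 | 8-hydroxy-9-acetoxy compound | O[C@H]1[C@H]2[C@H](CSc3ccccc3)C(=O)O[C@H]2/C=C(/C)CC/C=C(/C(=O)OC)[C@@H]1OC(C)=O | intermediate
30 | methacrylic anhydride | CC(=C)C(=O)OC(=O)C(C)=C | starting material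
31 | 8-O-methacrylate of 29 | C=C(C)C(=O)O[C@H]1[C@H]2[C@H](CSc3ccccc3)C(=O)O[C@H]2/C=C(/C)CC/C=C(/C(=O)OC)[C@@H]1OC(C)=O | intermediate
32 | sulfoxide of 31 (both configurations at sulfur) | C=C(C)C(=O)O[C@H]1[C@H]2[C@H](CS(=O)c3ccccc3)C(=O)O[C@H]2/C=C(/C)CC/C=C(/C(=O)OC)[C@@H]1OC(C)=O | intermediate
33 | methyl (1(10)E,4Z)-9-acetoxy-8-methacryloyloxygermacra-1(10),4,11(13)-trien-12,6-olid-14-oate (4,5-deoxy target) | C=C(C)C(=O)O[C@H]1[C@H]2C(=C)C(=O)O[C@H]2/C=C(/C)CC/C=C(/C(=O)OC)[C@@H]1OC(C)=O | intermediate
34 | CNP0153978.6 | C=C(C)C(=O)O[C@H]1[C@H]2C(=C)C(=O)O[C@H]2[C@@H]2O[C@]2(C)CC/C=C(/C(=O)OC)[C@@H]1OC(C)=O | target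

**Step count and risks**

Total step count: 22. Longest linear sequence: 22 steps (from 1).

Steps most likely to fail:

Step 15. The zwitterion formed after the Michael addition may collapse to the open-chain vinylogous adduct instead of closing the cyclobutene, the enol silane may be protodesilylated, or the sulfide and lactone may tie up the silyl Lewis acid. The fallback runs the same two-carbon insertion without any acid. It sets out from ketone 20: condensation with pyrrolidine (molecular sieves, PhH) should give the less substituted pyrrolidine enamine F1. This should add methyl propiolate 22 in Et2O at rt to give the aminocyclobutene F2, which opens spontaneously to the ring-enlarged dienamine ester F3. Buffered hydrolysis (AcOH/NaOAc, aqueous THF) returns to keto ester 25.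

Step 16. Hydride may add conjugately to C1 of the doubly activated alkene, or the ring conformation may override Felkin–Anh control and send hydride to the wrong face of C9. The fallback uses O8 to deliver the hydride. It sets out from 25: HF·pyridine should give the α-hydroxy ketone F4. Me4NBH(OAc)3 in MeCN/AcOH at −20 °C should bind O8 and transfer hydride intramolecularly to the C9 face syn to O8, a reagent that leaves enoates alone, giving the trans-8,9-diol F5. Selective acetylation of the less hindered allylic O9–H (Ac2O, 2,4,6-collidine, −20 °C) comes back to the route at 29.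

Step 22. The peracid may attack the alkene face syn to O6 (poor facial selectivity in the flexible ten-membered ring). The fallback brings the oxirane oxygen in as a nucleophile from the opposite face. It sets out from 33: NBS in aqueous THF at 0 °C should give the bromohydrin F6 (bromonium ion on the face the peracid prefers, water opening at the tertiary C4 from the other face). Ag2O in CH2Cl2 should then close the oxirane by SN2 displacement at C5, which comes back to the route at the target 34.

Further compounds
F1 | step 15 | C9=C2 pyrrolidine enamine of 20 | CC(C)(C)[Si](C)(C)O[C@H]1[C@H]2[C@H](CSc3ccccc3)C(=O)O[C@H]2/C=C(/C)C/C=C1/N1CCCC1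
F2 | step 15 | cis-fused 1-(pyrrolidin-1-yl)bicyclo[6.2.0]dec-9-ene-9-carboxylate (aminocyclobutene) | CC(C)(C)[Si](C)(C)O[C@H]1[C@H]2[C@H](CSc3ccccc3)C(=O)O[C@H]2/C=C(/C)CC2C=C(C(=O)OC)C12N1CCCC1
F3 | step 15 | ten-membered 9-(pyrrolidin-1-yl)-9,1-diene ester (dienamine) | CC(C)(C)[Si](C)(C)O[C@H]1[C@H]2[C@H](CSc3ccccc3)C(=O)O[C@H]2/C=C(/C)CC=CC(C(=O)OC)=C1N1CCCC1
F4 | step 16 | 8-hydroxy-9-oxo keto ester (25 without the silyl group) | O[C@H]1[C@H]2[C@H](CSc3ccccc3)C(=O)O[C@H]2/C=C(/C)CC/C=C(/C(=O)OC)C1=O
F5 | step 16 | trans-8,9-diol (9S) | O[C@H]1[C@H]2[C@H](CSc3ccccc3)C(=O)O[C@H]2/C=C(/C)CC/C=C(/C(=O)OC)[C@@H]1O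
F6 | step 22 | bromohydrin of 33 (C4–OH, C5–Br, anti) | C=C(C)C(=O)O[C@H]1[C@H]2C(=C)C(=O)O[C@H]2[C@@H](Br)[C@](C)(O)CC/C=C(/C(=O)OC)[C@@H]1OC(C)=O
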